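200 turnovers per catalyst are needed at a loading of 0.5 mol% to turn the whole charge of starting material into target. The bench rule counts turnovers as target over loading: a catalyst good for a fixed count stops at that count, whatever the charge.

| flask | starting material | gas phase | catalyst | remark | time |
|---|---|---|---|---|---|
| west | 0.015 M | 7.7 mM (held) | 0.5 mol% | run made earlier |  |
| south-east | 0.022 M | 7.7 mM (held) | 0.5 mol% | run made earlier |  |
| flask | 0.029 M | 7.7 mM (held) | 0.5 mol% |  | 1.0 h |

| run | time / min | target / % |
|---|---|---|
| west | 2.00 | 5.0 |
| west | 6.00 | 20.2 |
| west | 10.0 | 31.7 |
| west | 15.0 | 40.4 |
| west | 20.0 | 48.2 |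
| west | 30.0 | 52.4 |
| west | 40.0 | 55.2 |
| south-east | 2.00 | 5.9 |
| south-east | 6.00 | 26.4 |
| south-east | 10.0 | 39.3 |
| south-east | 15.0 | 50.5 |
| south-east | 20.0 | 57.9 |
| south-east | 30.0 | 63.2 |
| south-east | 40.0 | 62.5 |

(readings scatter by 0.5 percentage points)

- the numbers in the tables scatter by 0.5 percentage points (one standard deviation)
- at the start none of the gas phase is in solution

- Friday's: doubling the saturation concentration of gas phase, all else as stated
- Thursday's: doubling the amount of catalyst, all else as stated
- Sunday's: doubling the transfer coefficient of the gas phase, all else as stated

- the target standing at 1.0 h, as a percentage of the starting material charged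
- the change that raises the amount of target at 1.0 h, in percent of the starting material charged most ("none" if none brings more than 2 percentage points) (Friday's / Thursday's / Sunday's / none)
- amount of target at 1.0 h, in percent of the starting material charged, after Friday's

At 40.0 min the west run stands at 110 turnovers and the south-east run at 125. The rule stops here: the loadings are equal, yet the two readings differ by 7.3 percentage points against a scatter of 0.5 points. What differs is the charge of starting material, and [catalyst] with it, 0.0750 mM against 0.110 mM.

My own reckoning therefore takes turnovers made over turnovers missed, a selectivity factor between a catalysed route and a background route. These odds are 1.22 in the west run and 1.67 in the south-east run. Divided by [catalyst], the south-east reading gives 15.2 mM⁻¹, the turnover odds per [catalyst].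

The flask, at 0.145 mM, then has odds of 2.20, so 68.7 % target. Thursday's doubles [catalyst] and gives 81.5 %, so this reckoning picks it; the two runs do not vary the gas, with a saturation concentration of 7.7 mM in both, so they put no price on Friday's or Sunday's.

The forecast says 68 % and picks Friday's, at 78 %, where this reckoning picks Thursday's; in its words, “Doubling saturation doubles both the intrinsic rate and the gas supply”.

The flask gives 63.8 %. Thursday's gains 7.9 points, more than Friday's, which gives 62.9 %, or Sunday's, which moves the target by −0.29 points.

    starting material + dissolved gas + catalyst → catalyst + target (k = 1700 L² mol⁻² s⁻¹)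
    target ⇌ isomer of the product (K = 0.770, k = 6.80 × 10⁻⁵ s⁻¹)
    starting material + dissolved gas → uncatalysed product (k = 0.0770 L mol⁻¹ s⁻¹)
    gas phase ⇌ dissolved gas, rate k4*(csat - [dissolved gas]) (kL = 0.0140 s⁻¹)

The reckoned odds of 2.20 exceed the flask's target odds of 1.76, with 12.4 % isomer of the product and 23.8 % uncatalysed product beside the target at 1.00 h. At 0.113 h the catalysed step in the flask uses starting material 3.2 times as fast as the uncatalysed step, and dissolved gas by the same ratio, 3.2. A second flask at 0.0073 M, same loading, has reckoned odds of 0.553, so 35.6 % target; computed, it gives 37.2 %.

Readings and results were computed from invented constants, noise included.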